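**Retrosynthetic overview**
- The target is the symmetric dimer of 3-hydroxy-5-[2-(2-methoxyphenyl)ethyl]-2-methyl-1,4-benzoquinone, and the central quinone–quinone bond is cut last. Both carbons of that bond are electrophilic enone β-carbons in the monomer, so one half is used as its hydroquinone (same carbon, now nucleophilic) and adds to the other half; FeCl3 then restores both quinones.
- Monomer quinone ⇐ Teuber oxidation of 5-[2-(2-methoxyphenyl)ethyl]-2-methylresorcinol.
- Resorcinol ⇐ one hydrogenation (C=O to CH2, two benzyl ethers off) of a deoxybenzoin ⇐ Ivanov–Claisen acylation of the 2-methoxyphenylacetic acid dianion by benzyl 3,5-bis(benzyloxy)-4-methylbenzoate ⇐ 3,5-dihydroxy-4-methylbenzoic acid.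
- Rings: none is built. All four six-membered rings come from commercial arenes; the first quinone ring is generated by oxidation in step 4, and both quinone rings of the dimer are set in step 5.

Assumption: the SMILES carries no stereodescriptor, so the target has no stereocentre and the hindered biquinone axis is taken as unspecified; no enantioselective step is needed.

**Step 1**
Reactants: 1 3,5-dihydroxy-4-methylbenzoic acid
Product: 2 benzyl 3,5-bis(benzyloxy)-4-methylbenzoate
Conditions: BnBr (3.3 equiv), K2CO3 (4 equiv), DMF, 60 °C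
Reagents that add atoms: benzyl bromide, BrCc1ccccc1
Why: Exhaustive Williamson O-alkylation of the carboxylate and both phenoxides gives, in one operation, an ester electrophile whose three benzyl groups are all removable later without touching an aryl methyl ether; no stereocentre is involved.

**Step 2**
Reactants: 2 benzyl 3,5-bis(benzyloxy)-4-methylbenzoate, 3 2-(2-methoxyphenyl)acetic acid
Product: 6 1-[3,5-bis(benzyloxy)-4-methylphenyl]-2-(2-methoxyphenyl)ethan-1-one, via magnesium enediolate 4 (not isolated), via keto acid 5 (not isolated)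
Conditions: 3 (2.2 equiv), iPrMgCl (4.3 equiv), THF, 0 °C to reflux; then 2, 50 °C; then 2 M HCl, 50 °C
Reagents that add atoms: none
Why: Ivanov-type Claisen condensation: the magnesium enediolate of the arylacetic acid is C-acylated by the ester, the product is held as its magnesium keto-carboxylate (no second addition), and acidification with warming decarboxylates the β-keto acid to the deoxybenzoin; the transient stereocentre of 5 is lost.

**Step 3**
Reactants: 6 1-[3,5-bis(benzyloxy)-4-methylphenyl]-2-(2-methoxyphenyl)ethan-1-one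
Product: 7 5-[2-(2-methoxyphenyl)ethyl]-2-methylbenzene-1,3-diol
Conditions: H2 (4 bar), 10% Pd/C, HClO4 (cat.), EtOAc/AcOH, 40 °C
Reagents that add atoms: none
Why: One catalytic hydrogenation cleaves both benzyl ethers and, with acid assistance, takes the aryl ketone through the benzylic alcohol to CH2 (benzylic hydrogenolysis), while the anisole ring and its methyl ether are inert; no stereocentre is formed.

**Step 4**
Reactants: 7 5-[2-(2-methoxyphenyl)ethyl]-2-methylbenzene-1,3-diol
Product: 8 3-hydroxy-5-[2-(2-methoxyphenyl)ethyl]-2-methylcyclohexa-2,5-diene-1,4-dione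
Conditions: (KSO3)2NO (2.5 equiv), KH2PO4 (aq, pH 6), acetone/H2O, 0 to 25 °C
Reagents that add atoms: Fremy's salt, dipotassium nitrosodisulfonate (KSO3)2NO, [K+].[K+].[O]N(S(=O)(=O)[O-])S(=O)(=O)[O-]
Why: Teuber oxidation: one equivalent of the nitroxyl radical removes the phenolic hydrogen and a second delivers oxygen to the free para position (the two para sites are equivalent by symmetry and the carbon between the hydroxyls is blocked by methyl), giving the 2-hydroxy-1,4-benzoquinone; the non-phenolic anisole ring does not react and no stereocentre is formed.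

**Step 5**
Reactants: 8 3-hydroxy-5-[2-(2-methoxyphenyl)ethyl]-2-methylcyclohexa-2,5-diene-1,4-dione (two molecules)
Product: 11 4,4'-dihydroxy-2,2'-bis[2-(2-methoxyphenyl)ethyl]-5,5'-dimethyl-[1,1'-bi(cyclohexane)]-1,1',4,4'-tetraene-3,3',6,6'-tetrone, via hydroquinone 9 (not isolated), via bis-hydroquinone 10 (not isolated)
Conditions: Zn dust (0.50 equiv), degassed AcOH, 25 °C; then TFA (20 vol%), N2, 25 to 40 °C; then FeCl3·6H2O (2.5 equiv), H2O, 25 °C
Reagents that add atoms: none
Why: Proposed new method: the bond joins the two C6 carbons, each the electrophilic β-carbon of the C4 enone in 8 (C1=O is deactivated as a vinylogous acid), so half of 8 is reduced to hydroquinone 9, where that carbon is the only free ring CH and is nucleophilic (ortho and para to OH; a redox-reversed, homoenolate-type d3 equivalent of the enone β-carbon, with 8 acting as the enolonium-type aryl-cation equivalent of 9); acid-promoted conjugate addition and tautomerisation give the fully substituted bis-hydroquinone 10, which cannot add again, and FeCl3 oxidises both rings to the quinone; closest known reaction type is the acid-catalysed quinone–hydroquinone coupling to diquinones (Erdtman type) followed by FeCl3 oxidation of hydroxyquinols; no stereocentre is formed and the hindered axis arises unresolved.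

**Compound list**
1 | 3,5-dihydroxy-4-methylbenzoic acid | Cc1c(O)cc(cc1O)C(=O)O | starting material
2 | benzyl 3,5-bis(benzyloxy)-4-methylbenzoate | Cc1c(OCc2ccccc2)cc(C(=O)OCc2ccccc2)cc1OCc1ccccc1 | intermediate
3 | 2-(2-methoxyphenyl)acetic acid | COc1ccccc1CC(=O)O | starting material
4 | bis(chloromagnesium) 2-(2-methoxyphenyl)ethene-1,1-diolate (Ivanov reagent of 3) | COc1ccccc1C=C(O[Mg]Cl)O[Mg]Cl | intermediate
5 | 3-[3,5-bis(benzyloxy)-4-methylphenyl]-2-(2-methoxyphenyl)-3-oxopropanoic acid (racemic, transient) | COc1ccccc1C(C(=O)O)C(=O)c1cc(OCc2ccccc2)c(C)c(OCc2ccccc2)c1 | intermediate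
6 | 1-[3,5-bis(benzyloxy)-4-methylphenyl]-2-(2-methoxyphenyl)ethan-1-one | COc1ccccc1CC(=O)c1cc(OCc2ccccc2)c(C)c(OCc2ccccc2)c1 | intermediate
7 | 5-[2-(2-methoxyphenyl)ethyl]-2-methylbenzene-1,3-diol | COc1ccccc1CCc1cc(O)c(C)c(O)c1 | intermediate
8 | 3-hydroxy-5-[2-(2-methoxyphenyl)ethyl]-2-methylcyclohexa-2,5-diene-1,4-dione | COc1ccccc1CCC1=CC(=O)C(C)=C(O)C1=O | intermediate
9 | 6-[2-(2-methoxyphenyl)ethyl]-3-methylbenzene-1,2,4-triol | COc1ccccc1CCc1cc(O)c(C)c(O)c1O | intermediate
10 | 6,6'-bis[2-(2-methoxyphenyl)ethyl]-3,3'-dimethyl-[1,1'-biphenyl]-2,2',4,4',5,5'-hexol | COc1ccccc1CCc1c(O)c(O)c(C)c(O)c1-c1c(O)c(C)c(O)c(O)c1CCc1ccccc1OC | intermediate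
11 | 4,4'-dihydroxy-2,2'-bis[2-(2-methoxyphenyl)ethyl]-5,5'-dimethyl-[1,1'-bi(cyclohexane)]-1,1',4,4'-tetraene-3,3',6,6'-tetrone | COc1ccccc1CCC1=C(C2=C(CCc3ccccc3OC)C(=O)C(O)=C(C)C2=O)C(=O)C(C)=C(O)C1=O | target

**Totals**
Total step count: 5. Longest linear sequence: 5 steps (1 → 2 → 6 → 7 → 8 → 11).

**Three steps most likely to fail**

Step 5 (highest risk). Quinone 8 is a deactivated acceptor, a tetra-ortho-substituted axis must form, and C–O coupling or acid-induced dibenzofuran formation from 10 can compete. Unreacted 9 is returned to 8 by the FeCl3 treatment and can be recycled. The fallback sets out from 8 and makes the axis by metal-mediated reductive coupling of a protected aryl iodide. Reductive methylation (Na2S2O4, then Me2SO4, K2CO3, acetone) gives 1,3,4-trimethoxy-5-[2-(2-methoxyphenyl)ethyl]-2-methylbenzene F1. Iodination at the single free position of the trioxygenated ring (NIS, cat. TFA, MeCN) gives 1-iodo-2,4,5-trimethoxy-6-[2-(2-methoxyphenyl)ethyl]-3-methylbenzene F2. Ullmann homocoupling (activated Cu powder, DMF, 150 °C) gives 2,2',4,4',5,5'-hexamethoxy-6,6'-bis[2-(2-methoxyphenyl)ethyl]-3,3'-dimethyl-1,1'-biphenyl F3. Oxidative demethylation of the para-dimethoxy pair in each ring with (NH4)2Ce(NO3)6 (MeCN/H2O, 0 °C) gives 4,4'-dimethoxy-2,2'-bis[2-(2-methoxyphenyl)ethyl]-5,5'-dimethyl-[1,1'-bi(cyclohexane)]-1,1',4,4'-tetraene-3,3',6,6'-tetrone F4. Hydrolysis of the two vinylogous esters (aq. NaOH, MeOH, then HCl) leaves the anisole ethers intact and comes back to the route at 11.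

Step 4. Teuber oxidation of a free resorcinol can be low-yielding, because the product 8 is an electrophile for unreacted 7. The fallback sets out from 7 and installs the third oxygen by formylation and Dakin oxidation. Vilsmeier–Haack formylation (POCl3, DMF, MeCN, 0 to 25 °C, aqueous hydrolysis) of the far more activated resorcinol ring gives 2,4-dihydroxy-6-[2-(2-methoxyphenyl)ethyl]-3-methylbenzaldehyde F5. Dakin oxidation (H2O2, NaOH, degassed H2O/THF, 0 °C) passes through 2,4-dihydroxy-6-[2-(2-methoxyphenyl)ethyl]-3-methylphenyl formate F6 to triol 9. Oxidation of 9 with FeCl3 (aq. MeCN) comes back to the route at 8.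

Step 3. The hydrogenation may stop at the benzylic carbinol, since the meta-oxygenated ring gives little assistance to C–O hydrogenolysis. The fallback sets out from 6 and removes the oxygen by elimination. NaBH4 (MeOH/THF, 0 °C) gives racemic 1-[3,5-bis(benzyloxy)-4-methylphenyl]-2-(2-methoxyphenyl)ethan-1-ol F7. Acid-catalysed dehydration (TsOH, toluene, reflux, Dean–Stark) gives 1,3-bis(benzyloxy)-5-[(E)-2-(2-methoxyphenyl)ethenyl]-2-methylbenzene F8. Hydrogenation (H2, Pd/C, EtOAc/EtOH, 25 °C) saturates the alkene and cleaves both benzyl ethers, coming back to the route at 7.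

**Further compounds**
F1 | step 5 | 1,3,4-trimethoxy-5-[2-(2-methoxyphenyl)ethyl]-2-methylbenzene | COc1ccccc1CCc1cc(OC)c(C)c(OC)c1OC
F2 | step 5 | 1-iodo-2,4,5-trimethoxy-6-[2-(2-methoxyphenyl)ethyl]-3-methylbenzene | COc1ccccc1CCc1c(I)c(OC)c(C)c(OC)c1OC
F3 | step 5 | 2,2',4,4',5,5'-hexamethoxy-6,6'-bis[2-(2-methoxyphenyl)ethyl]-3,3'-dimethyl-1,1'-biphenyl | COc1ccccc1CCc1c(OC)c(OC)c(C)c(OC)c1-c1c(OC)c(C)c(OC)c(OC)c1CCc1ccccc1OC
F4 | step 5 | 4,4'-dimethoxy-2,2'-bis[2-(2-methoxyphenyl)ethyl]-5,5'-dimethyl-[1,1'-bi(cyclohexane)]-1,1',4,4'-tetraene-3,3',6,6'-tetrone | COc1ccccc1CCC1=C(C2=C(CCc3ccccc3OC)C(=O)C(OC)=C(C)C2=O)C(=O)C(C)=C(OC)C1=O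
F5 | step 4 | 2,4-dihydroxy-6-[2-(2-methoxyphenyl)ethyl]-3-methylbenzaldehyde | COc1ccccc1CCc1cc(O)c(C)c(O)c1C=O
F6 | step 4 | 2,4-dihydroxy-6-[2-(2-methoxyphenyl)ethyl]-3-methylphenyl formate | COc1ccccc1CCc1cc(O)c(C)c(O)c1OC=O
F7 | step 3 | 1-[3,5-bis(benzyloxy)-4-methylphenyl]-2-(2-methoxyphenyl)ethan-1-ol (racemic) | COc1ccccc1CC(O)c1cc(OCc2ccccc2)c(C)c(OCc2ccccc2)c1
F8 | step 3 | 1,3-bis(benzyloxy)-5-[(E)-2-(2-methoxyphenyl)ethenyl]-2-methylbenzene | COc1ccccc1/C=C/c1cc(OCc2ccccc2)c(C)c(OCc2ccccc2)c1
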